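**Strategy**

The chain is cut at the C11'–C12' single bond (carotenoid locants), the sp2–sp2 link between the C13'-methyl alkene and the C9'-methyl alkene, five chain carbons from the 3',5'-dihydroxycyclohexylidene ring. The key step exploits the retro pattern: both ring carbons C6 and C6' carry exocyclic C=C bonds, so each half is a vinylogous enol derivative. A C25 polyenal is enolised from ring C4 through to the carbonyl and trapped as a retro octaenyl triflate; an epoxy-ionone is opened to a cyclohexylidene dienal and homologated to a C15 trienyl boronate. One Suzuki–Miyaura coupling joins them and completes the undecaene; (4R,6R)-actinol supplies all three stereocentres.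

Key step: step 15

Remark on the chemistry: locants follow carotenoid numbering, unprimed (C1–C15) for the half ending in the hydroxycyclohexene ring and primed (C1'–C15') for the half ending in the dihydroxycyclohexylidene ring. Compounds 1, 5, 9 and 13 are taken as commercially available, and all polyene steps are run under argon with exclusion of light.

**Route**

Step 1
Reactants: 1 (4R,6R)-4-hydroxy-2,2,6-trimethylcyclohexan-1-one ((4R,6R)-actinol)
Product: 2 (4R,6R)-4-[(tert-butyldimethylsilyl)oxy]-2,2,6-trimethylcyclohexan-1-one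
Conditions: TBSCl, imidazole, DMF, rt
Reagents that add atoms: tert-butyldimethylsilyl chloride, CC(C)(C)[Si](C)(C)Cl
Why: Standard silylation of the unhindered secondary alcohol; neither stereocentre is touched.

Step 2
Reactants: 2 (4R,6R)-4-[(tert-butyldimethylsilyl)oxy]-2,2,6-trimethylcyclohexan-1-one
Product: 4 (4R)-4-[(tert-butyldimethylsilyl)oxy]-2,6,6-trimethylcyclohex-1-en-1-yl trifluoromethanesulfonate, via lithium enolate 3 (not isolated)
Conditions: LDA, THF, −78 °C; then PhNTf2, −78 → 0 °C
Reagents that add atoms: N-phenylbis(trifluoromethanesulfonimide), O=S(=O)(N(c1ccccc1)S(=O)(=O)C(F)(F)F)C(F)(F)F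
Why: Enolisation is possible only toward C6 (C2 is quaternary) and O-triflation of the enolate gives the tetrasubstituted enol triflate; the C6 stereocentre is erased on purpose and the carbinol centre is untouched.

Step 3
Reactants: 5 (E)-3-methylpent-2-en-4-yn-1-ol
Product: 6 (2E,4E)-3-methyl-5-(tributylstannyl)penta-2,4-dien-1-ol
Conditions: Bu3SnH, PdCl2(PPh3)2 (2 mol %), THF, 0 °C
Reagents that add atoms: tributyltin hydride, CCCC[SnH](CCCC)CCCC
Why: Palladium-catalysed syn-hydrostannation of the terminal alkyne should place tin at the terminus and give the (E)-alkenylstannane; the existing (E)-alkene is retained.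

Step 4
Reactants: 4 (4R)-4-[(tert-butyldimethylsilyl)oxy]-2,6,6-trimethylcyclohex-1-en-1-yl trifluoromethanesulfonate; 6 (2E,4E)-3-methyl-5-(tributylstannyl)penta-2,4-dien-1-ol
Product: 7 (2E,4E)-5-[(4R)-4-[(tert-butyldimethylsilyl)oxy]-2,6,6-trimethylcyclohex-1-en-1-yl]-3-methylpenta-2,4-dien-1-ol
Conditions: Pd2(dba)3 (5 mol %), AsPh3 (40 mol %), NMP, 60 °C
Reagents that add atoms: none
Why: Stille coupling of an alkenyl triflate with an alkenylstannane; the weakly donating arsine ligand in a polar solvent is chosen to speed transmetalation at the hindered cyclohexenyl palladium, and both alkene geometries are retained.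

Step 5
Reactants: 7 (2E,4E)-5-[(4R)-4-[(tert-butyldimethylsilyl)oxy]-2,6,6-trimethylcyclohex-1-en-1-yl]-3-methylpenta-2,4-dien-1-ol
Product: 8 [(2E,4E)-5-[(4R)-4-[(tert-butyldimethylsilyl)oxy]-2,6,6-trimethylcyclohex-1-en-1-yl]-3-methylpenta-2,4-dien-1-yl]triphenylphosphonium bromide
Conditions: PPh3·HBr, CH2Cl2, 0 °C → rt
Reagents that add atoms: triphenylphosphine hydrobromide, Br.P(c1ccccc1)(c1ccccc1)c1ccccc1
Why: Standard formation of a C15 Wittig salt: the dienylic alcohol ionises to a pentadienyl cation that phosphine captures at the terminus to give the conjugated all-E salt; the non-protic solvent should spare the silyl ether.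

Step 6
Reactants: 8 [(2E,4E)-5-[(4R)-4-[(tert-butyldimethylsilyl)oxy]-2,6,6-trimethylcyclohex-1-en-1-yl]-3-methylpenta-2,4-dien-1-yl]triphenylphosphonium bromide; 9 (2E,4E,6E)-2,7-dimethylocta-2,4,6-trienedial (3 equiv)
Product: 10 (2E,4E,6E,8E,10E,12E)-13-[(4R)-4-[(tert-butyldimethylsilyl)oxy]-2,6,6-trimethylcyclohex-1-en-1-yl]-2,7,11-trimethyltrideca-2,4,6,8,10,12-hexaenal
Conditions: NaOMe, MeOH–CH2Cl2, 0 °C → rt; then I2 (cat.), CH2Cl2, rt, daylight
Reagents that add atoms: none
Why: Wittig olefination with excess dialdehyde should stop after one condensation because the product polyenal is the weaker electrophile, and iodine-catalysed equilibration converts the new C11=C12 bond to E.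

Step 7
Reactants: 10 (2E,4E,6E,8E,10E,12E)-13-[(4R)-4-[(tert-butyldimethylsilyl)oxy]-2,6,6-trimethylcyclohex-1-en-1-yl]-2,7,11-trimethyltrideca-2,4,6,8,10,12-hexaenal
Product: 12 (1E,3E,5E,7E,9E,11E)-13-[(1E,4S)-4-[(tert-butyldimethylsilyl)oxy]-2,6,6-trimethylcyclohex-2-en-1-ylidene]-2,7,11-trimethyltrideca-1,3,5,7,9,11-hexaen-1-yl trifluoromethanesulfonate, via potassium polyenolate 11 (not isolated)
Conditions: t-BuOK (1.1 equiv), THF–DMPU, −78 → −40 °C; then PhNTf2, −78 → 0 °C
Reagents that add atoms: N-phenylbis(trifluoromethanesulfonimide), O=S(=O)(N(c1ccccc1)S(=O)(=O)C(F)(F)F)C(F)(F)F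
Why: Proposed new method: the ring C4–H is vinylogously acidic through C5=C6, the six chain C=C bonds and the C=O, so reversible deprotonation with alkoxide should funnel, by proton shuttling, to the fully linear polyenolate (ring C4=C5, exocyclic C6=C7, enolate C13'=C12'–O), and hard O-sulfonylation fixes it as the retro enol triflate; E at C13'=C12' follows from the s-trans enal conformer, E at C6=C7 from avoidance of the in-plane C5 methyl, and the remaining new double bonds arise from s-trans single bonds; the closest known reaction types are γ-deprotonation/O-triflation of enals to 1,3-dienyl triflates and the retro isomerisation of retinoids (anhydroretinol type).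

Step 8
Reactants: 4 (4R)-4-[(tert-butyldimethylsilyl)oxy]-2,6,6-trimethylcyclohex-1-en-1-yl trifluoromethanesulfonate; 13 but-3-en-2-one (methyl vinyl ketone)
Product: 14 (E)-4-[(4R)-4-[(tert-butyldimethylsilyl)oxy]-2,6,6-trimethylcyclohex-1-en-1-yl]but-3-en-2-one
Conditions: Pd(OAc)2 (5 mol %), PPh3 (10 mol %), Et3N, DMF, 70 °C
Reagents that add atoms: none
Why: Heck reaction of an enol triflate with an enone; syn-insertion and β-hydride elimination give the (E)-dienone.

Step 9
Reactants: 14 (E)-4-[(4R)-4-[(tert-butyldimethylsilyl)oxy]-2,6,6-trimethylcyclohex-1-en-1-yl]but-3-en-2-one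
Product: 15 (E)-4-[(4R)-4-hydroxy-2,6,6-trimethylcyclohex-1-en-1-yl]but-3-en-2-one
Conditions: TBAF, THF, rt
Reagents that add atoms: none
Why: Fluoride cleavage of the silyl ether frees the homoallylic hydroxyl needed to direct the next step.

Step 10
Reactants: 15 (E)-4-[(4R)-4-hydroxy-2,6,6-trimethylcyclohex-1-en-1-yl]but-3-en-2-one
Product: 16 (E)-4-[(1R,4S,6S)-4-hydroxy-2,2,6-trimethyl-7-oxabicyclo[4.1.0]heptan-1-yl]but-3-en-2-one (epoxide syn to the hydroxyl)
Conditions: VO(acac)2 (5 mol %), t-BuOOH (decane), CH2Cl2, 0 °C → rt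
Reagents that add atoms: tert-butyl hydroperoxide, CC(C)(C)OO
Why: Hydroxyl-directed vanadium-catalysed epoxidation: the vanadate ester of the homoallylic alcohol delivers oxygen to the ring C5'=C6' bond on the face of the hydroxyl, which sets C5' and C6' by substrate control; the electron-poor enone alkene should not react.

Step 11
Reactants: 16 (E)-4-[(1R,4S,6S)-4-hydroxy-2,2,6-trimethyl-7-oxabicyclo[4.1.0]heptan-1-yl]but-3-en-2-one
Product: 17 (1R,4R,6S)-2,2,6-trimethyl-1-[(E)-3-oxobut-1-en-1-yl]-7-oxabicyclo[4.1.0]heptan-4-yl benzoate (ester anti to the epoxide)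
Conditions: PhCO2H, PPh3, DIAD, THF, 0 °C → rt
Reagents that add atoms: benzoic acid, OC(=O)c1ccccc1
Why: Mitsunobu reaction: SN2 displacement inverts the secondary carbinol to the C3' configuration of the target and leaves it protected; the cis-epoxide cannot participate from the rear.

Step 12
Reactants: 17 (1R,4R,6S)-2,2,6-trimethyl-1-[(E)-3-oxobut-1-en-1-yl]-7-oxabicyclo[4.1.0]heptan-4-yl benzoate
Product: 18 (1R,4R,6S)-1-[(1E)-4-methoxy-3-methylbuta-1,3-dien-1-yl]-2,2,6-trimethyl-7-oxabicyclo[4.1.0]heptan-4-yl benzoate (E/Z mixture at the enol ether)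
Conditions: MeOCH2PPh3Cl, KHMDS, THF, 0 °C; then 17, −78 → 0 °C
Reagents that add atoms: (methoxymethyl)triphenylphosphonium chloride, COC[P+](c1ccccc1)(c1ccccc1)c1ccccc1.[Cl-]
Why: Wittig methoxymethylenation adds C10' by 1,2-attack at the ketone, which should react faster with the ylide than the benzoate; the enol ether geometry is irrelevant.

Step 13
Reactants: 18 (1R,4R,6S)-1-[(1E)-4-methoxy-3-methylbuta-1,3-dien-1-yl]-2,2,6-trimethyl-7-oxabicyclo[4.1.0]heptan-4-yl benzoate
Product: 20 (1R,3S,4E)-3-hydroxy-3,5,5-trimethyl-4-[(2E)-3-methyl-4-oxobut-2-en-1-ylidene]cyclohexyl benzoate, via epoxy enal 19 (not isolated)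
Conditions: PPTS (cat.), acetone–H2O, 0 °C; then DBU, CH2Cl2, 0 °C → rt
Reagents that add atoms: water, O
Why: Enol ether hydrolysis gives the β,γ-unsaturated aldehyde, whose dienolate expels the allylic epoxide oxygen from C6' in a vinylogous E1cB opening (the vinylogue of the β,γ-epoxy carbonyl to γ-hydroxy enone isomerisation), so C5' keeps its C–O bond and configuration; C8'=C9' should form E as the conjugated enal, and C6'=C7' should form E because the reacting rotamer keeps C8' away from the eclipsed C5' methyl.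

Step 14
Reactants: 20 (1R,3S,4E)-3-hydroxy-3,5,5-trimethyl-4-[(2E)-3-methyl-4-oxobut-2-en-1-ylidene]cyclohexyl benzoate
Product: 21 (1R,3S,4E)-3-hydroxy-3,5,5-trimethyl-4-[(2E,4E)-3-methyl-5-(4,4,5,5-tetramethyl-1,3,2-dioxaborolan-2-yl)penta-2,4-dien-1-ylidene]cyclohexyl benzoate
Conditions: Cl2CHBpin, CrCl2, LiI, THF, rt
Reagents that add atoms: 2-(dichloromethyl)-4,4,5,5-tetramethyl-1,3,2-dioxaborolane, CC1(C)OB(C(Cl)Cl)OC1(C)C
Why: Takai-type boryl olefination through a geminal dichromium species adds C11' and should give the (E)-alkenylboronate; chromium(II) tolerates the ester and the free tertiary alcohol.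

Step 15
Reactants: 12 (1E,3E,5E,7E,9E,11E)-13-[(1E,4S)-4-[(tert-butyldimethylsilyl)oxy]-2,6,6-trimethylcyclohex-2-en-1-ylidene]-2,7,11-trimethyltrideca-1,3,5,7,9,11-hexaen-1-yl trifluoromethanesulfonate; 21 (1R,3S,4E)-3-hydroxy-3,5,5-trimethyl-4-[(2E,4E)-3-methyl-5-(4,4,5,5-tetramethyl-1,3,2-dioxaborolan-2-yl)penta-2,4-dien-1-ylidene]cyclohexyl benzoate
Product: 22 the all-E target skeleton carrying a tert-butyldimethylsilyl ether on the cyclohexene carbinol (C3) and a benzoate on the secondary carbinol of the cyclohexylidene ring (C3'), with the tertiary C5' hydroxyl free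
Conditions: Pd(dppf)Cl2 (5 mol %), K3PO4 (aq.), THF, rt, dark, Ar
Reagents that add atoms: none
Why: Pd(0) adds oxidatively to the C12'–OTf bond of 12 with retention, the phosphate-activated alkenylboronate 21 transfers its C11' alkenyl group to palladium, and reductive elimination forms the C11'–C12' σ-bond between two sp2 carbons with retention of both alkene geometries. The closest known reaction type is the Suzuki–Miyaura coupling of alkenyl triflates with alkenyl pinacolboronates used for retinoid and carotenoid polyenes. No ring is closed and no stereocentre is created; the E geometries at C13'=C12' and C11'=C10' are carried over from 12 and 21. The step needs chemoselectivity for the enol triflate in the presence of a benzoate, a free tertiary allylic alcohol, a silyl ether and two light- and acid-sensitive polyenes, and it must not scramble E/Z geometry. This should be secured by the high reactivity of the alkenyl triflate toward Pd(0), a weak base at room temperature, and exclusion of light and oxygen. In this one operation the octaene of 12 and the triene of 21 merge into the complete retro undecaene of the target.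

Step 16
Reactants: 22 the silyl- and benzoyl-protected target
Product: 24 target triol CNP0269135.1 (all-E; 3S in the cyclohexene ring; 3'R,5'S in the cyclohexylidene ring), via monobenzoate 23 (not isolated)
Conditions: TBAF, THF, 0 °C → rt; then K2CO3, MeOH, rt
Reagents that add atoms: none
Why: Fluoride desilylation followed by methanolysis of the benzoate removes both groups under basic conditions only, which should spare the acid-labile polyenylic C3 alcohol and the tertiary allylic C5' alcohol.

**Compound list**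

1 | (4R,6R)-4-hydroxy-2,2,6-trimethylcyclohexan-1-one ((4R,6R)-actinol) | O=C1[C@H](C)C[C@@H](O)CC1(C)C | starting material
2 | (4R,6R)-4-[(tert-butyldimethylsilyl)oxy]-2,2,6-trimethylcyclohexan-1-one | O=C1[C@H](C)C[C@@H](O[Si](C)(C)C(C)(C)C)CC1(C)C | intermediate
3 | lithium (4R)-4-[(tert-butyldimethylsilyl)oxy]-2,6,6-trimethylcyclohex-1-en-1-olate | [Li+].[O-]C1=C(C)C[C@@H](O[Si](C)(C)C(C)(C)C)CC1(C)C | intermediate
4 | (4R)-4-[(tert-butyldimethylsilyl)oxy]-2,6,6-trimethylcyclohex-1-en-1-yl trifluoromethanesulfonate | CC1=C(OS(=O)(=O)C(F)(F)F)C(C)(C)C[C@H](O[Si](C)(C)C(C)(C)C)C1 | intermediate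
5 | (E)-3-methylpent-2-en-4-yn-1-ol | C#C/C(C)=C/CO | starting material
6 | (2E,4E)-3-methyl-5-(tributylstannyl)penta-2,4-dien-1-ol | CCCC[Sn](CCCC)(CCCC)/C=C/C(C)=C/CO | intermediate
7 | (2E,4E)-5-[(4R)-4-[(tert-butyldimethylsilyl)oxy]-2,6,6-trimethylcyclohex-1-en-1-yl]-3-methylpenta-2,4-dien-1-ol | CC1=C(/C=C/C(C)=C/CO)C(C)(C)C[C@H](O[Si](C)(C)C(C)(C)C)C1 | intermediate
8 | [(2E,4E)-5-[(4R)-4-[(tert-butyldimethylsilyl)oxy]-2,6,6-trimethylcyclohex-1-en-1-yl]-3-methylpenta-2,4-dien-1-yl]triphenylphosphonium bromide | CC1=C(/C=C/C(C)=C/C[P+](c2ccccc2)(c2ccccc2)c2ccccc2)C(C)(C)C[C@H](O[Si](C)(C)C(C)(C)C)C1.[Br-] | intermediate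
9 | (2E,4E,6E)-2,7-dimethylocta-2,4,6-trienedial | O=C/C(C)=C/C=C/C=C(C)/C=O | starting material
10 | (2E,4E,6E,8E,10E,12E)-13-[(4R)-4-[(tert-butyldimethylsilyl)oxy]-2,6,6-trimethylcyclohex-1-en-1-yl]-2,7,11-trimethyltrideca-2,4,6,8,10,12-hexaenal | CC1=C(/C=C/C(C)=C/C=C/C(C)=C/C=C/C=C(C)/C=O)C(C)(C)C[C@H](O[Si](C)(C)C(C)(C)C)C1 | intermediate
11 | potassium (1E,3E,5E,7E,9E,11E)-13-[(1E,4S)-4-[(tert-butyldimethylsilyl)oxy]-2,6,6-trimethylcyclohex-2-en-1-ylidene]-2,7,11-trimethyltrideca-1,3,5,7,9,11-hexaen-1-olate | CC1=C[C@@H](O[Si](C)(C)C(C)(C)C)CC(C)(C)\C1=C/C=C(C)/C=C/C=C(C)/C=C/C=C/C(C)=C/[O-].[K+] | intermediate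
12 | (1E,3E,5E,7E,9E,11E)-13-[(1E,4S)-4-[(tert-butyldimethylsilyl)oxy]-2,6,6-trimethylcyclohex-2-en-1-ylidene]-2,7,11-trimethyltrideca-1,3,5,7,9,11-hexaen-1-yl trifluoromethanesulfonate | CC1=C[C@@H](O[Si](C)(C)C(C)(C)C)CC(C)(C)\C1=C/C=C(C)/C=C/C=C(C)/C=C/C=C/C(C)=C/OS(=O)(=O)C(F)(F)F | intermediate
13 | but-3-en-2-one (methyl vinyl ketone) | CC(=O)C=C | starting material
14 | (E)-4-[(4R)-4-[(tert-butyldimethylsilyl)oxy]-2,6,6-trimethylcyclohex-1-en-1-yl]but-3-en-2-one | CC(=O)/C=C/C1=C(C)C[C@@H](O[Si](C)(C)C(C)(C)C)CC1(C)C | intermediate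
15 | (E)-4-[(4R)-4-hydroxy-2,6,6-trimethylcyclohex-1-en-1-yl]but-3-en-2-one | CC(=O)/C=C/C1=C(C)C[C@@H](O)CC1(C)C | intermediate
16 | (E)-4-[(1R,4S,6S)-4-hydroxy-2,2,6-trimethyl-7-oxabicyclo[4.1.0]heptan-1-yl]but-3-en-2-one | CC(=O)/C=C/[C@]12O[C@@]1(C)C[C@@H](O)CC2(C)C | intermediate
17 | (1R,4R,6S)-2,2,6-trimethyl-1-[(E)-3-oxobut-1-en-1-yl]-7-oxabicyclo[4.1.0]heptan-4-yl benzoate | CC(=O)/C=C/[C@]12O[C@@]1(C)C[C@H](OC(=O)c3ccccc3)CC2(C)C | intermediate
18 | (1R,4R,6S)-1-[(1E)-4-methoxy-3-methylbuta-1,3-dien-1-yl]-2,2,6-trimethyl-7-oxabicyclo[4.1.0]heptan-4-yl benzoate (E/Z mixture at the enol ether) | COC=C(C)/C=C/[C@]12O[C@@]1(C)C[C@H](OC(=O)c3ccccc3)CC2(C)C | intermediate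
19 | (1R,4R,6S)-2,2,6-trimethyl-1-[(1E)-3-methyl-4-oxobut-1-en-1-yl]-7-oxabicyclo[4.1.0]heptan-4-yl benzoate (both side-chain epimers) | O=CC(C)/C=C/[C@]12O[C@@]1(C)C[C@H](OC(=O)c3ccccc3)CC2(C)C | intermediate
20 | (1R,3S,4E)-3-hydroxy-3,5,5-trimethyl-4-[(2E)-3-methyl-4-oxobut-2-en-1-ylidene]cyclohexyl benzoate | O=C/C(C)=C/C=C1\C(C)(C)C[C@@H](OC(=O)c2ccccc2)C[C@]1(C)O | intermediate
21 | (1R,3S,4E)-3-hydroxy-3,5,5-trimethyl-4-[(2E,4E)-3-methyl-5-(4,4,5,5-tetramethyl-1,3,2-dioxaborolan-2-yl)penta-2,4-dien-1-ylidene]cyclohexyl benzoate | CC1(C)OB(/C=C/C(C)=C/C=C2\C(C)(C)C[C@@H](OC(=O)c3ccccc3)C[C@]2(C)O)OC1(C)C | intermediate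
22 | all-E target skeleton with C3 tert-butyldimethylsilyl ether and C3' benzoate (C5' hydroxyl free) | CC1=C[C@@H](O[Si](C)(C)C(C)(C)C)CC(C)(C)\C1=C/C=C(C)/C=C/C=C(C)/C=C/C=C/C(C)=C/C=C/C(C)=C/C=C1\C(C)(C)C[C@@H](OC(=O)c2ccccc2)C[C@]1(C)O | intermediate
23 | all-E target skeleton with C3' benzoate only | CC1=C[C@@H](O)CC(C)(C)\C1=C/C=C(C)/C=C/C=C(C)/C=C/C=C/C(C)=C/C=C/C(C)=C/C=C1\C(C)(C)C[C@@H](OC(=O)c2ccccc2)C[C@]1(C)O | intermediate
24 | target triol CNP0269135.1 (all-E; 3S; 3'R,5'S) | CC1=C[C@@H](O)CC(C)(C)\C1=C/C=C(C)/C=C/C=C(C)/C=C/C=C/C(C)=C/C=C/C(C)=C/C=C1\C(C)(C)C[C@@H](O)C[C@]1(C)O | target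

**Step count and risks**

Total steps: 16. Longest linear sequence: 11 steps (steps 1, 2, 8, 9, 10, 11, 12, 13, 14, 15, 16).

Most likely to fail, first: step 7, the labelled step. The base may remove a proton from the chain methyl groups on C13 or C9 or from the ring methyl on C5 instead of from C4. The polyenolate may also add to unreacted aldehyde or expel the C3 silyloxy group, so that isomeric or degraded triflates form. The fallback uses known chemistry, sets out from 10 and 20 and comes back at 22. Dienal 20 is converted by Takai iodo-olefination (CHI3, CrCl2, THF) into the (E)-alkenyl iodide F1. Nozaki–Hiyama–Kishi coupling of F1 with aldehyde 10 (CrCl2, cat. NiCl2, DMSO–THF) forms the same C11'–C12' bond and gives the bis-allylic carbinol F2 as both C12' epimers. Treatment with MsCl and Et3N at −40 °C ionises the C12' mesylate to a fully delocalised polyenyl cation, which loses H-4 in an anhydroretinol-type retro dehydration to give 22; the tertiary alcohol is not sulfonylated.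

Second: step 15. The enol triflate may hydrolyse or the boronate may protodeboronate under the aqueous basic conditions before transmetalation, and slow coupling gives time for E/Z scrambling of the polyenes. The fallback sets out from 20 and comes back at 22. Stannyl olefination of 20 with (dibromomethyl)tributylstannane, CrCl2 and LiI gives the (E)-alkenylstannane F3, which is joined to triflate 12 by a base-free Stille coupling (Pd2(dba)3, AsPh3, NMP, rt).

Third: step 13. During the acidic hydrolysis of the enol ether the activated allylic epoxide may open prematurely and cyclise through O5' onto C8' to a furanoid ether, or solvolyse, before the base-induced opening can take place. The fallback sets out from 17 and comes back at 20 without any acid stronger than acetic acid. Darzens condensation of ketone 17 with methyl chloroacetate and NaOMe, which also cleaves the benzoate, gives the glycidic ester F4. Saponification (NaOH, MeOH–H2O) and buffered decarboxylation (AcOH–pyridine, 40 °C) release the same dienolate, which opens the ring epoxide to the dihydroxy dienal F5. Selective benzoylation of the secondary hydroxyl (BzCl, pyridine, 0 °C) returns 20.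

Further compounds

F1 | step 7 | (1R,3S,4E)-3-hydroxy-4-[(2E,4E)-5-iodo-3-methylpenta-2,4-dien-1-ylidene]-3,5,5-trimethylcyclohexyl benzoate | I/C=C/C(C)=C/C=C1\C(C)(C)C[C@@H](OC(=O)c2ccccc2)C[C@]1(C)O
F2 | step 7 | C12' carbinol from addition of the alkenyl group of F1 to aldehyde 10 (both C12' epimers) | CC1=C(/C=C/C(C)=C/C=C/C(C)=C/C=C/C=C(C)/C(O)/C=C/C(C)=C/C=C2\C(C)(C)C[C@@H](OC(=O)c3ccccc3)C[C@]2(C)O)C(C)(C)C[C@H](O[Si](C)(C)C(C)(C)C)C1
F3 | step 15 | (1R,3S,4E)-3-hydroxy-3,5,5-trimethyl-4-[(2E,4E)-3-methyl-5-(tributylstannyl)penta-2,4-dien-1-ylidene]cyclohexyl benzoate | CCCC[Sn](CCCC)(CCCC)/C=C/C(C)=C/C=C1\C(C)(C)C[C@@H](OC(=O)c2ccccc2)C[C@]1(C)O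
F4 | step 13 | methyl 3-[(E)-2-[(1R,4R,6S)-4-hydroxy-2,2,6-trimethyl-7-oxabicyclo[4.1.0]heptan-1-yl]ethenyl]-3-methyloxirane-2-carboxylate (glycidate diastereomers) | COC(=O)C1OC1(C)/C=C/[C@]23O[C@@]2(C)C[C@H](O)CC3(C)C
F5 | step 13 | (2E,4E)-4-[(2S,4R)-2,4-dihydroxy-2,6,6-trimethylcyclohexylidene]-2-methylbut-2-enal | O=C/C(C)=C/C=C1\C(C)(C)C[C@@H](O)C[C@]1(C)O
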